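**Retrosynthetic overview** (pterocarpan numbering: ring A = C1–C4a/C11b, ring B = O5/C6, ring C = O11, ring D = C6b–C10a, ring E = dimethylpyran on ring A, ring F = hydroxy-dimethyl-dihydropyran on ring D)

1. Ring C closes last: the C11a–O11 bond comes from acid-induced closure of a cis-isoflavan-4-ol, and C6a/C11a are set together by Ru-catalysed asymmetric transfer hydrogenation with dynamic kinetic resolution of 2'-hydroxyisoflavone 20. Isoflavone 20 is cut at the C6a–C6b bond (Suzuki) into iodochromone 11 (rings A, E) and boronate 18 (rings D, F).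
2. Hidden repetition: rings A/E and rings D/F are the same unit, a 2,2-dimethylpyran fused to a 1,3-dioxygenated six-membered carbocycle with its carbon substituent ortho to the second oxygen, so both halves are drawn from one bicyclic ketone, 7.
3. Enabling feature: O3–C3/C4/C4a–O5 of ring A (and O9–C9/C10/C10a–O11 of ring D) is a cyclohexane-1,3-dione in disguise. At the dione oxidation level the carbon between the two oxygens carries an aminomethylene carbon that accepts an isobutenyl Grignard reagent, and the resulting 1-oxatriene closes by oxa-6π electrocyclisation; this forms the bond between the two olefinic CH carbons of ring E and its O–CMe2 bond in one operation, with no dearomatisation.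
4. The partly saturated ring of 7 is then substituted at its only enolisable CH2 and aromatised late (acetylation/DDQ to ring A, selenoxide elimination to ring D). The ring-F carbinol comes from Jacobsen epoxidation and hydride opening of the same pyran.
5. Order of ring formation: pyran E/F (step 2), arene A (step 4), the pyranone that becomes ring B (step 6), arene D (step 7), ring C (step 14).

Key step: step 2

Remark: the SMILES is read as (6aR,11aR) with an (R) carbinol in ring F; metalated forms of numbered compounds (lithium enolates, the aryllithium of step 11, magnesium salts) are treated as those compounds under the conditions of the step and carry no number of their own.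

**Route**

Step 1
Reactants: 1 cyclohexane-1,3-dione; 2 N,N-dimethylformamide dimethyl acetal
Product: 3 2-[(dimethylamino)methylidene]cyclohexane-1,3-dione
Conditions: 2 (1.2 equiv), toluene, 23 → 80 °C
Reagents that add atoms: none
Why: Aminomethylenation of the acidic C2 methylene of a 1,3-dione with an amide acetal (enaminone formation) is a standard condensation and should give the push–pull alkene 3 with loss of two methanol.

Step 2
Reactants: 3 2-[(dimethylamino)methylidene]cyclohexane-1,3-dione; 4 (2-methylprop-1-en-1-yl)magnesium bromide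
Product: 7 2,2-dimethyl-7,8-dihydro-2H-chromen-5(6H)-one, via Mannich base 5 (not isolated), via oxatriene 6 (not isolated)
Conditions: 4 (1.2 equiv), THF, −40 → 0 °C; then AcOH, H2O, 23 → 45 °C
Reagents that add atoms: none
Why: Proposed new method: the alkenyl Grignard reagent should add in 1,4-fashion to the exocyclic aminomethylene carbon of 3, the one carbon activated by both carbonyl groups, which forms the CH–CH bond of the later pyran and gives the chelated magnesium dionate of Mannich base 5; the closest known reaction type is the addition–elimination of Grignard reagents to β-(dimethylamino)enones that turns enaminones into enones. The dionate cannot expel an amide ion, so the amine should stay in place until the quench and a second addition is excluded; acetic acid then protonates nitrogen and E1cB loss of dimethylamine from 5 gives the 1-oxatriene 6, the intermediate of the known Knoevenagel/oxa-6π annulation of 1,3-diones with enals. Ring closure is a thermal disrotatory oxa-6π electrocyclisation of the O=C–C=C–C=C unit of 6 that forms the O–CMe2 bond and the six-membered 2H-pyran. Because either carbonyl of the symmetrical dione can act as the oxygen terminus, the reactive s-cis geometry is always at hand, and because the carbocycle is not yet aromatic no dearomatised quinone methide has to be generated, so the equilibrium should lie on the side of 7. No stereocentre is formed. The selectivity needed is 1,4- over 1,2-addition and single over double addition, and the vinylogous-amide character of both carbonyl groups together with the stability of the magnesium dionate should secure it.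

Step 3
Reactants: 7 2,2-dimethyl-7,8-dihydro-2H-chromen-5(6H)-one
Product: 8 6-acetyl-2,2-dimethyl-7,8-dihydro-2H-chromen-5(6H)-one
Conditions: LDA (1.15 equiv), THF, −78 °C; MeC(O)N(OMe)Me, −78 → 0 °C; then 1 M HCl
Reagents that add atoms: N-methoxy-N-methylacetamide, CC(=O)N(C)OC
Why: Kinetic deprotonation of the vinylogous ester occurs at C6, the only CH2 next to the carbonyl, and Claisen-type C-acylation of this enolate by the Weinreb amide through a chelated tetrahedral adduct should place the acetyl group regiospecifically and give the enolised β-diketone.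

Step 4
Reactants: 8 6-acetyl-2,2-dimethyl-7,8-dihydro-2H-chromen-5(6H)-one
Product: 9 1-(5-hydroxy-2,2-dimethyl-2H-chromen-6-yl)ethan-1-one
Conditions: DDQ (1.1 equiv), 1,4-dioxane, 23 → 80 °C
Reagents that add atoms: none
Why: DDQ dehydrogenation of the enolised β-diketone removes the C7 and C8 hydrogens and the dienone tautomerises to the hydrogen-bonded o-hydroxyacetophenone, so that ring A is aromatised with the acetyl group fixed ortho to the phenol while the pyran alkene offers no abstractable hydride.

Step 5
Reactants: 9 1-(5-hydroxy-2,2-dimethyl-2H-chromen-6-yl)ethan-1-one; 2 N,N-dimethylformamide dimethyl acetal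
Product: 10 (E)-3-(dimethylamino)-1-(5-hydroxy-2,2-dimethyl-2H-chromen-6-yl)prop-2-en-1-one
Conditions: 2 (2 equiv), toluene, 95 °C
Reagents that add atoms: none
Why: Condensation of the methyl ketone with the amide acetal should give the (E)-enaminone, the standard precursor of 3-halochromones (enaminone formation).

Step 6
Reactants: 10 (E)-3-(dimethylamino)-1-(5-hydroxy-2,2-dimethyl-2H-chromen-6-yl)prop-2-en-1-one
Product: 11 3-iodo-8,8-dimethyl-4H,8H-pyrano[2,3-f]chromen-4-one
Conditions: I2 (1.5 equiv), pyridine, CHCl3, 23 °C
Reagents that add atoms: iodine, II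
Why: Iodination of the enaminone at its α-carbon, attack of the phenol on the iminium carbon and loss of dimethylamine should give the 3-iodochromone (iodine-mediated enaminone cyclisation), which is expected to outpace any reversible addition of iodine to the pyran alkene.

Step 7
Reactants: 7 2,2-dimethyl-7,8-dihydro-2H-chromen-5(6H)-one
Product: 14 2,2-dimethyl-2H-chromen-5-ol, via selenide 12 (not isolated), via selenoxide 13 (not isolated)
Conditions: LDA, THF, −78 °C; PhSeCl; then H2O2 (30%), pyridine, CH2Cl2, 0 → 23 °C
Reagents that add atoms: none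
Why: Selenenylation of the same kinetic enolate gives selenide 12, whose selenoxide 13 should undergo syn-elimination into the C6–C7 bond, and the cyclohexadienone tautomerises to the phenol, so that ring D is aromatised late with C6 left as the only free position ortho to the hydroxyl (α-selenenylation/selenoxide elimination).

Step 8
Reactants: 14 2,2-dimethyl-2H-chromen-5-ol
Product: 15 5-(methoxymethoxy)-2,2-dimethyl-2H-chromene
Conditions: MOMCl, i-Pr2NEt, CH2Cl2, 0 → 23 °C
Reagents that add atoms: chloromethyl methyl ether, COCCl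
Why: Standard O-alkylation of the phenol gives the MOM ether, which protects the phenol through the oxidation and hydride steps and serves as the directing group in step 11.

Step 9
Reactants: 15 5-(methoxymethoxy)-2,2-dimethyl-2H-chromene
Product: 16 (3R,4R)-3,4-epoxy-5-(methoxymethoxy)-2,2-dimethylchromane
Conditions: (R,R)-(salen)MnCl [Jacobsen's catalyst, salen = N,N'-bis(3,5-di-tert-butylsalicylidene)cyclohexane-1,2-diamine dianion] (3 mol%), NaOCl (aq, pH 11.3), 4-phenylpyridine N-oxide, CH2Cl2, 0 °C
Reagents that add atoms: sodium hypochlorite, [Na+].[O-]Cl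
Why: Jacobsen–Katsuki epoxidation is highly face-selective for 2,2-dimethylchromenes, and the (R,R)-ligand is expected to deliver oxygen to the face that gives the (3R,4R)-epoxide, which sets the later carbinol centre; the labile epoxide is carried on crude.

Step 10
Reactants: 16 (3R,4R)-3,4-epoxy-5-(methoxymethoxy)-2,2-dimethylchromane
Product: 17 (3R)-5-(methoxymethoxy)-2,2-dimethyl-3,4-dihydro-2H-chromen-3-ol
Conditions: LiAlH4, THF, 0 → 23 °C
Reagents that add atoms: none
Why: Hydride should open the epoxide by SN2 attack at the benzylic C4, because C3 is shielded by the adjacent quaternary carbon, so the C3–O bond and its (R) configuration stay untouched (regioselective reductive epoxide opening).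

Step 11
Reactants: 17 (3R)-5-(methoxymethoxy)-2,2-dimethyl-3,4-dihydro-2H-chromen-3-ol
Product: 18 (3R)-5-(methoxymethoxy)-2,2-dimethyl-6-(4,4,5,5-tetramethyl-1,3,2-dioxaborolan-2-yl)-3,4-dihydro-2H-chromen-3-ol
Conditions: n-BuLi (2.4 equiv), TMEDA, THF, −78 → 0 °C; i-PrOBpin, −78 → 23 °C; then AcOH
Reagents that add atoms: 2-isopropoxy-4,4,5,5-tetramethyl-1,3,2-dioxaborolane, CC(C)OB1OC(C)(C)C(C)(C)O1
Why: Directed ortho-metalation: after deprotonation of the alcohol the MOM ether should direct lithiation to C6, its only free ortho position, and the aryllithium is trapped by the borate ester to give the pinacol boronate.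

Step 12
Reactants: 11 3-iodo-8,8-dimethyl-4H,8H-pyrano[2,3-f]chromen-4-one; 18 (3R)-5-(methoxymethoxy)-2,2-dimethyl-6-(4,4,5,5-tetramethyl-1,3,2-dioxaborolan-2-yl)-3,4-dihydro-2H-chromen-3-ol
Product: 19 3-[(3R)-3-hydroxy-5-(methoxymethoxy)-2,2-dimethyl-3,4-dihydro-2H-chromen-6-yl]-8,8-dimethyl-4H,8H-pyrano[2,3-f]chromen-4-one
Conditions: Pd(dppf)Cl2 (5 mol%), K2CO3, 1,4-dioxane/H2O, 80 °C
Reagents that add atoms: none
Why: Suzuki–Miyaura coupling of 3-iodochromones with arylboron reagents is the standard isoflavone synthesis; oxidative addition of the carbon–iodine bond to zerovalent palladium is fast and the free alcohol, MOM ether and pyran alkene are spectators.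

Step 13
Reactants: 19 3-[(3R)-3-hydroxy-5-(methoxymethoxy)-2,2-dimethyl-3,4-dihydro-2H-chromen-6-yl]-8,8-dimethyl-4H,8H-pyrano[2,3-f]chromen-4-one
Product: 20 3-[(3R)-3,5-dihydroxy-2,2-dimethyl-3,4-dihydro-2H-chromen-6-yl]-8,8-dimethyl-4H,8H-pyrano[2,3-f]chromen-4-one
Conditions: HCl (cat.), MeOH, 40 °C
Reagents that add atoms: none
Why: Acid-catalysed acetal exchange with methanol cleaves the aryl MOM ether at a stage where no benzylic alcohol is present and the pyran alkene, attached to the electron-poor chromone, should tolerate the mild acid (MOM deprotection).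

Step 14
Reactants: 20 3-[(3R)-3,5-dihydroxy-2,2-dimethyl-3,4-dihydro-2H-chromen-6-yl]-8,8-dimethyl-4H,8H-pyrano[2,3-f]chromen-4-one
Product: 23 target CNP0126417.1, via isoflavanone 21 (not isolated), via cis-isoflavan-4-ol 22 (not isolated)
Conditions: RuCl[(R,R)-TsDPEN](p-cymene) (5 mol%), HCO2H/Et3N (5:2), EtOAc, 40 °C; then HCl (2 M in EtOH), 23 °C
Reagents that add atoms: none
Why: Noyori–Ikariya transfer hydrogenation should first reduce the chromone C2=C3 bond to the base-epimerisable isoflavanone 21 and then reduce its ketone with dynamic kinetic resolution, the (R,R)-catalyst being expected (as for aryl ketones) to give the (4R) carbinol and, through the favoured cis transition state, the (3R) centre that becomes C6a, after which acid ionises the benzylic alcohol to a cation stabilised by the para ring-E oxygen and the 2'-phenol captures it in a 5-exo closure that can only be cis-fused, fixing C11a as (R).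

**Compound list**

1 | cyclohexane-1,3-dione | O=C1CCCC(=O)C1 | starting material
2 | N,N-dimethylformamide dimethyl acetal | COC(OC)N(C)C | starting material
3 | 2-[(dimethylamino)methylidene]cyclohexane-1,3-dione | CN(C)C=C1C(=O)CCCC1=O | intermediate
4 | (2-methylprop-1-en-1-yl)magnesium bromide | CC(C)=C[Mg]Br | starting material
5 | 2-[1-(dimethylamino)-3-methylbut-2-en-1-yl]-3-hydroxycyclohex-2-en-1-one (Mannich base) | CC(C)=CC(N(C)C)C1=C(O)CCCC1=O | intermediate (not isolated)
6 | 2-(3-methylbut-2-en-1-ylidene)cyclohexane-1,3-dione (oxatriene) | CC(C)=CC=C1C(=O)CCCC1=O | intermediate (not isolated)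
7 | 2,2-dimethyl-7,8-dihydro-2H-chromen-5(6H)-one | CC1(C)C=CC2=C(O1)CCCC2=O | intermediate
8 | 6-acetyl-2,2-dimethyl-7,8-dihydro-2H-chromen-5(6H)-one | CC(=O)C1CCC2=C(C=CC(C)(C)O2)C1=O | intermediate
9 | 1-(5-hydroxy-2,2-dimethyl-2H-chromen-6-yl)ethan-1-one | CC(=O)c1ccc2OC(C)(C)C=Cc2c1O | intermediate
10 | (E)-3-(dimethylamino)-1-(5-hydroxy-2,2-dimethyl-2H-chromen-6-yl)prop-2-en-1-one | CN(C)/C=C/C(=O)c1ccc2OC(C)(C)C=Cc2c1O | intermediate
11 | 3-iodo-8,8-dimethyl-4H,8H-pyrano[2,3-f]chromen-4-one | O=c1c(I)coc2c1ccc1OC(C)(C)C=Cc12 | intermediate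
12 | 2,2-dimethyl-6-(phenylselanyl)-7,8-dihydro-2H-chromen-5(6H)-one (selenide) | CC1(C)C=CC2=C(O1)CCC([Se]c1ccccc1)C2=O | intermediate (not isolated)
13 | 2,2-dimethyl-6-(phenylseleninyl)-7,8-dihydro-2H-chromen-5(6H)-one (selenoxide) | CC1(C)C=CC2=C(O1)CCC([Se](=O)c1ccccc1)C2=O | intermediate (not isolated)
14 | 2,2-dimethyl-2H-chromen-5-ol | CC1(C)C=Cc2c(O)cccc2O1 | intermediate
15 | 5-(methoxymethoxy)-2,2-dimethyl-2H-chromene | COCOc1cccc2OC(C)(C)C=Cc12 | intermediate
16 | (3R,4R)-3,4-epoxy-5-(methoxymethoxy)-2,2-dimethylchromane | COCOc1cccc2OC(C)(C)[C@@H]3O[C@@H]3c12 | intermediate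
17 | (3R)-5-(methoxymethoxy)-2,2-dimethyl-3,4-dihydro-2H-chromen-3-ol | COCOc1cccc2OC(C)(C)[C@H](O)Cc12 | intermediate
18 | (3R)-5-(methoxymethoxy)-2,2-dimethyl-6-(4,4,5,5-tetramethyl-1,3,2-dioxaborolan-2-yl)-3,4-dihydro-2H-chromen-3-ol | COCOc1c(B3OC(C)(C)C(C)(C)O3)ccc2OC(C)(C)[C@H](O)Cc12 | intermediate
19 | 3-[(3R)-3-hydroxy-5-(methoxymethoxy)-2,2-dimethyl-3,4-dihydro-2H-chromen-6-yl]-8,8-dimethyl-4H,8H-pyrano[2,3-f]chromen-4-one | COCOc1c(-c3coc4c(ccc5OC(C)(C)C=Cc45)c3=O)ccc2OC(C)(C)[C@H](O)Cc12 | intermediate
20 | 3-[(3R)-3,5-dihydroxy-2,2-dimethyl-3,4-dihydro-2H-chromen-6-yl]-8,8-dimethyl-4H,8H-pyrano[2,3-f]chromen-4-one | Oc1c(-c3coc4c(ccc5OC(C)(C)C=Cc45)c3=O)ccc2OC(C)(C)[C@H](O)Cc12 | intermediate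
21 | 3-[(3R)-3,5-dihydroxy-2,2-dimethyl-3,4-dihydro-2H-chromen-6-yl]-8,8-dimethyl-2,3-dihydro-4H,8H-pyrano[2,3-f]chromen-4-one (isoflavanone, C3 epimerising) | Oc1c(C3COc4c(ccc5OC(C)(C)C=Cc45)C3=O)ccc2OC(C)(C)[C@H](O)Cc12 | intermediate (not isolated)
22 | (3R,4R)-3-[(3R)-3,5-dihydroxy-2,2-dimethyl-3,4-dihydro-2H-chromen-6-yl]-8,8-dimethyl-3,4-dihydro-2H,8H-pyrano[2,3-f]chromen-4-ol (cis-isoflavan-4-ol) | Oc1c([C@@H]3COc4c(ccc5OC(C)(C)C=Cc45)[C@@H]3O)ccc2OC(C)(C)[C@H](O)Cc12 | intermediate (not isolated)
23 | CNP0126417.1: (6aR,11aR)-pterocarpan with a 2,2-dimethyl-2H-pyran fused at O3/C4 (ring E) and a (3R)-3-hydroxy-2,2-dimethyl-3,4-dihydro-2H-pyran fused at O9/C10 (ring F) | CC1(C)C=Cc2c(ccc3c2OC[C@H]2c4ccc5c(c4O[C@@H]32)C[C@@H](O)C(C)(C)O5)O1 | target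

**Step count and risks**

Total step count: 14. Longest linear sequence: 10 steps (steps 1, 2, 7, 8, 9, 10, 11, 12, 13, 14); the other branch (steps 3–6) joins at step 12.

Steps most likely to fail:

Step 2 (proposed new method). The basic Grignard reagent may enolise 3 or add 1,2 to a carbonyl group, or amine loss may occur before the quench and open the way to double addition. The fallback uses known chemistry that makes the same two bonds at the aromatic oxidation level. It sets out from Grignard reagent 4, which is added in excess (3.5 equiv, THF, 0 → 23 °C) to commercial 2,6-dihydroxybenzaldehyde to give 2-(1-hydroxy-3-methylbut-2-en-1-yl)benzene-1,3-diol F1. Mild acid (PPTS, toluene, 60 °C) should dehydrate it through the vinyl ortho-quinone methide and the same oxa-6π closure to chromenol 14, where the route is rejoined for the ring-D branch. The ring-A branch is then fed from MOM ether 15 by ortho-lithiation (n-BuLi, TMEDA) and acylation with N-methoxy-N-methylacetamide to 1-[5-(methoxymethoxy)-2,2-dimethyl-2H-chromen-6-yl]ethan-1-one F2, and MOM cleavage (HCl, MeOH) returns to 9. Steps 1, 3, 4 and 7 then fall away.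

Step 14. Conjugate reduction of the chromone alkene may be slow, epimerisation of 21 may be incomplete (erosion of the dynamic kinetic resolution), the carbinol may dehydrate to the isoflav-3-ene, or ethanol may add to the ring-E alkene under acid. The fallback is the classical achiral hydride route, with the ring-F carbinol as internal resolving element. From 20, NaBH4 (THF/EtOH, 0 → 23 °C) should give the stereoisomer mixture of 3-[(3R)-3,5-dihydroxy-2,2-dimethyl-3,4-dihydro-2H-chromen-6-yl]-8,8-dimethyl-3,4-dihydro-2H,8H-pyrano[2,3-f]chromen-4-ol F3. BF3·OEt2 (CH2Cl2, −20 °C) should then close it to the two cis-fused pterocarpans, 23 and its (6aS,11aS)-diastereomer F4. Because of the (R)-carbinol these are diastereomers and should be separable by chromatography or crystallisation; the route is rejoined at 23.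

Step 11. Ring lithiation of the lithium alkoxide aggregate may be incomplete, deprotonation may compete at C8 or at the benzylic C4 methylene, and the electron-rich boronate may protodeboronate. The fallback installs halogen first and boron by palladium catalysis. From 15, ortho-lithiation (n-BuLi, TMEDA, THF, 0 °C) and quenching with 1,2-dibromotetrachloroethane should give 6-bromo-5-(methoxymethoxy)-2,2-dimethyl-2H-chromene F5. The conditions of steps 9 and 10 should then give (3R,4R)-6-bromo-3,4-epoxy-5-(methoxymethoxy)-2,2-dimethylchromane F6 and (3R)-6-bromo-5-(methoxymethoxy)-2,2-dimethyl-3,4-dihydro-2H-chromen-3-ol F7. Miyaura borylation (B2pin2, Pd(dppf)Cl2, KOAc, 1,4-dioxane, 90 °C) returns to 18.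

**Further compounds**

F1 | step 2 | 2-(1-hydroxy-3-methylbut-2-en-1-yl)benzene-1,3-diol | CC(C)=CC(O)c1c(O)cccc1O
F2 | step 2 | 1-[5-(methoxymethoxy)-2,2-dimethyl-2H-chromen-6-yl]ethan-1-one | COCOc1c(C(C)=O)ccc2OC(C)(C)C=Cc12
F3 | step 14 | 3-[(3R)-3,5-dihydroxy-2,2-dimethyl-3,4-dihydro-2H-chromen-6-yl]-8,8-dimethyl-3,4-dihydro-2H,8H-pyrano[2,3-f]chromen-4-ol (C3/C4 stereoisomer mixture) | Oc1c(C3COc4c(ccc5OC(C)(C)C=Cc45)C3O)ccc2OC(C)(C)[C@H](O)Cc12
F4 | step 14 | (6aS,11aS)-diastereomer of 23 | CC1(C)C=Cc2c(ccc3c2OC[C@@H]2c4ccc5c(c4O[C@H]32)C[C@@H](O)C(C)(C)O5)O1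
F5 | step 11 | 6-bromo-5-(methoxymethoxy)-2,2-dimethyl-2H-chromene | COCOc1c(Br)ccc2OC(C)(C)C=Cc12
F6 | step 11 | (3R,4R)-6-bromo-3,4-epoxy-5-(methoxymethoxy)-2,2-dimethylchromane | COCOc1c(Br)ccc2OC(C)(C)[C@@H]3O[C@@H]3c12
F7 | step 11 | (3R)-6-bromo-5-(methoxymethoxy)-2,2-dimethyl-3,4-dihydro-2H-chromen-3-ol | COCOc1c(Br)ccc2OC(C)(C)[C@H](O)Cc12
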